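**Plan**

Cuts: the five O–benzyl bonds go first. Next, C2–C3 and O1–C2 of the acacetin ring C are cut, which frees 4-methoxybenzoyl chloride and a 2-hydroxydeoxybenzoin. Then the bond between the ketone carbon and the acacetin ring A is cut (aryllithium plus arylacetaldehyde), and last the C6–CH2 bond of the apigenin half (an allyl group placed by a Claisen rearrangement).
Enabling feature: acacetin C3 (ring C) is bonded directly to apigenin C6. C3 can therefore be carried as a CH2 lying between the future C4 carbonyl on the acacetin ring A and the apigenin ring A. The future O1 sits beside it as a free phenol that can pass an aroyl group to this acidic carbon.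
Forward: apigenin supplies three rings ready-made, and its C6 receives a two-carbon arm by O5-allylation, [3,3] shift and oxidative cleavage. A phloroglucinol-derived aryllithium is added as the acacetin ring A. The acacetin ring C is the only ring built, and it closes as ring B arrives. Hydrogenolysis ends the route.
Stereochemistry: the target has no stereocentre. The sp3 centres that arise on the way are racemic and are erased by oxidation or dehydration.

Key step: step 11

Remark on the chemistry: the C3–C6 biaryl bond has four ortho substituents and may be a stereogenic axis. The target structure carries no axial descriptor, so the racemic (or freely rotating) compound is taken as the target.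
Naming: "5,7,4'-tri-O-benzylapigenin-6-yl" means the 5,7-bis(benzyloxy)-2-[4-(benzyloxy)phenyl]-4-oxo-4H-chromen-6-yl group.

**Route**

Step 1
Reactants: 1 apigenin
Product: 2 7,4'-di-O-benzylapigenin (5-OH free)
Conditions: BnBr (2.1 equiv), K2CO3, DMF, rt
Reagents that add atoms: benzyl bromide, BrCc1ccccc1
Why: Williamson etherification: the acidic 7-OH and 4'-OH are alkylated, while the 5-OH, hydrogen-bonded to the C4 carbonyl, should stay untouched at room temperature with two equivalents of halide.

Step 2
Reactants: 2 7,4'-di-O-benzylapigenin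
Product: 3 5-O-allyl-7,4'-di-O-benzylapigenin
Conditions: allyl bromide (excess), K2CO3, DMF, 70 °C
Reagents that add atoms: allyl bromide, C=CCBr
Why: Williamson etherification under forcing conditions: with no other phenol left, heat and excess halide overcome the chelation of the 5-OH, as is routine for 5-hydroxyflavones.

Step 3
Reactants: 3 5-O-allyl-7,4'-di-O-benzylapigenin
Product: 5 6-allyl-7,4'-di-O-benzylapigenin (5-OH free), via ortho-dienone 4 (not isolated)
Conditions: N,N-diethylaniline, 200–210 °C, Ar
Reagents that add atoms: none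
Why: Aromatic Claisen rearrangement: the [3,3] shift can reach only C6, because the other position ortho to O5 is the ring-fusion carbon C4a, and dienone 4 carries a hydrogen at C6 and should rearomatise at once in the basic solvent, so no onward Cope shift to C8 is expected.

Step 4
Reactants: 5 6-allyl-7,4'-di-O-benzylapigenin
Product: 6 6-allyl-5,7,4'-tri-O-benzylapigenin
Conditions: BnBr, K2CO3, n-Bu4NI (cat.), DMF, 80 °C
Reagents that add atoms: benzyl bromide, BrCc1ccccc1
Why: Williamson etherification with iodide catalysis: the chelated, flanked 5-OH needs heat, and it must be capped because a free phenol next to the side chain would later close onto a side-chain carbonyl to give a benzofuran.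

Step 5
Reactants: 6 6-allyl-5,7,4'-tri-O-benzylapigenin
Product: 8 (5,7,4'-tri-O-benzylapigenin-6-yl)acetaldehyde, via vicinal diol 7 (not isolated)
Conditions: OsO4 (cat.), NaIO4, 2,6-lutidine, dioxane–H2O, rt
Reagents that add atoms: osmium tetroxide (delivers the oxygen, catalytic), O=[Os](=O)(=O)=O; sodium periodate (terminal oxygen source), [Na+].[O-]I(=O)(=O)=O
Why: Lemieux–Johnson oxidative cleavage: OsO4 should dihydroxylate the isolated terminal alkene far faster than the conjugated, electron-poor C2–C3 bond of the pyranone, periodate cleaves diol 7 in the same flask, and lutidine holds back over-oxidation.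

Step 6
Reactants: 9 phloroglucinol
Product: 10 1,3,5-tris(methoxymethoxy)benzene
Conditions: NaH, MOMCl, DMF, 0 °C to rt
Reagents that add atoms: chloromethyl methyl ether, COCCl
Why: Threefold Williamson-type O-alkylation: the hard electrophile favours oxygen over ring carbon, and the symmetric product has only one kind of ring CH, so the later metalation raises no regiochemical question.

Step 7
Reactants: 10 1,3,5-tris(methoxymethoxy)benzene; 8 (5,7,4'-tri-O-benzylapigenin-6-yl)acetaldehyde
Product: 12 (±)-1-[2,4,6-tris(methoxymethoxy)phenyl]-2-(5,7,4'-tri-O-benzylapigenin-6-yl)ethanol, via aryllithium 11 (not isolated)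
Conditions: 10 (1.3 equiv), n-BuLi (1.2 equiv), THF, 0 °C to rt; cool to −78 °C and add slowly to 8 in THF, −78 °C; AcOH quench at −78 °C
Reagents that add atoms: none
Why: Directed ortho-metalation followed by 1,2-addition of an aryllithium to an aldehyde: every ring CH of 10 lies between two coordinating OMOM groups, the aldehyde should outrun the vinylogous-ester carbonyl of the flavone at −78 °C when 11 is never in excess, this carbanion route avoids Lewis-acid acylation or Fries conditions that would strip the benzyl ether peri to the apigenin carbonyl, and the racemic carbinol centre is erased in step 8.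

Step 8
Reactants: 12 (±)-1-[2,4,6-tris(methoxymethoxy)phenyl]-2-(5,7,4'-tri-O-benzylapigenin-6-yl)ethanol
Product: 13 1-[2,4,6-tris(methoxymethoxy)phenyl]-2-(5,7,4'-tri-O-benzylapigenin-6-yl)ethanone
Conditions: Dess–Martin periodinane, NaHCO3, CH2Cl2, 0 °C to rt
Reagents that add atoms: none
Why: Dess–Martin oxidation: the buffered, non-acidic oxidant should turn the hindered secondary benzylic alcohol into the ketone without ionising the very electron-rich carbinol, which would otherwise dehydrate to the stilbene.

Step 9
Reactants: 13 1-[2,4,6-tris(methoxymethoxy)phenyl]-2-(5,7,4'-tri-O-benzylapigenin-6-yl)ethanone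
Product: 14 1-(2,4,6-trihydroxyphenyl)-2-(5,7,4'-tri-O-benzylapigenin-6-yl)ethanone
Conditions: conc. HCl (cat.), MeOH–THF, 45 °C
Reagents that add atoms: none
Why: Acid-catalysed transacetalisation (MOM cleavage): the three phenolic acetals, needed only to steer the lithiation, exchange with methanol under catalytic acid that should be too mild at this temperature to touch aryl benzyl ethers.

Step 10
Reactants: 14 1-(2,4,6-trihydroxyphenyl)-2-(5,7,4'-tri-O-benzylapigenin-6-yl)ethanone
Product: 15 1-[2-hydroxy-4,6-bis(benzyloxy)phenyl]-2-(5,7,4'-tri-O-benzylapigenin-6-yl)ethanone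
Conditions: BnBr (2.1 equiv), K2CO3 (2.2 equiv), DMF, rt to 40 °C
Reagents that add atoms: benzyl bromide, BrCc1ccccc1
Why: Chelation-controlled Williamson etherification: the para OH and one of the two equivalent ortho OH groups are alkylated while the last ortho OH is tied to the ketone by a hydrogen bond, which is the selectivity long used to make 2-hydroxy-4,6-bis(benzyloxy)acetophenone from phloroacetophenone, and it puts all five masked phenols under one kind of protecting group.

Step 11
Reactants: 15 1-[2-hydroxy-4,6-bis(benzyloxy)phenyl]-2-(5,7,4'-tri-O-benzylapigenin-6-yl)ethanone; 16 4-methoxybenzoyl chloride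
Product: 20 penta-O-benzyl ether of the target, via aryl ester 17 (not isolated), via 1,3-diketone 18 (not isolated), via hemiketal 19 (not isolated)
Conditions: 16 (1.5 equiv), DBU (3 equiv), dry pyridine, 0 °C then 110 °C
Reagents that add atoms: none
Why: The amine medium first aroylates the only free hydroxyl, the phenol ortho to the ketone, to give ester 17; DBU then removes a proton from the CH2, which is acidified by the ketone and its aryl substituent, and the carbanion attacks the nearby ester carbonyl within a six-membered cyclic array, moving the aroyl group from O to C (Baker–Venkataraman shift, C2–C3 formed) to give diketone 18. The phenoxide set free in this shift adds to the 4-methoxybenzoyl carbonyl in a 6-exo-trig closure (O1–C2 formed, hemiketal 19), and loss of water across C2–C3, helped by the acidic C3–H and the amine hydrochloride in the hot medium, should deliver the pyranone of 20. The closest known reaction type is the one-pot Baker–Venkataraman or Allan–Robinson aroylation of 2-hydroxydeoxybenzoins to 2,3-diarylchromones. No stereocentre remains, since the sp3 centres of 18 and 19 vanish on dehydration and the hindered C3–C6 axis forms as a racemate. The step needs acylation at a crowded carbon in place of oxygen and ring closure by the ring A oxygen alone: the first is secured by intramolecular delivery from the neighbouring oxygen, with any enol ester returned by the nucleophilic amines, and the second by the benzyl groups on both apigenin oxygens that flank the CH2, which rule out benzofuran closure. Because the 4-methoxy group enters with the acid chloride, no phenol ever has to be methylated selectively.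

Step 12
Reactants: 20 penta-O-benzyl ether of the target
Product: 21 target biflavone CNP0273516.0
Conditions: H2 (1 atm), 10% Pd/C, THF–MeOH, rt
Reagents that add atoms: none
Why: Catalytic hydrogenolysis of aryl benzyl ethers: the five O–CH2Ph bonds should be cleaved at atmospheric pressure, the aryl methyl ether is inert, and the two pyranone double bonds (one tetrasubstituted, one conjugated and trisubstituted) normally survive these conditions.

**Compound list**

1 | apigenin, 5,7-dihydroxy-2-(4-hydroxyphenyl)-4H-chromen-4-one | O=c1cc(-c2ccc(O)cc2)oc2cc(O)cc(O)c12 | starting material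
2 | 7,4'-di-O-benzylapigenin | O=c1cc(-c2ccc(OCc3ccccc3)cc2)oc2cc(OCc3ccccc3)cc(O)c12 | intermediate
3 | 5-O-allyl-7,4'-di-O-benzylapigenin | C=CCOc1cc(OCc2ccccc2)cc2oc(-c3ccc(OCc4ccccc4)cc3)cc(=O)c12 | intermediate
4 | ortho-dienone, racemic 6-allyl-7-(benzyloxy)-2-[4-(benzyloxy)phenyl]-6H-chromene-4,5-dione (forms in the flask) | C=CCC1C(=O)C2=C(C=C1OCc1ccccc1)OC(=CC2=O)c1ccc(OCc2ccccc2)cc1 | intermediate
5 | 6-allyl-7,4'-di-O-benzylapigenin | C=CCc1c(OCc2ccccc2)cc2oc(-c3ccc(OCc4ccccc4)cc3)cc(=O)c2c1O | intermediate
6 | 6-allyl-5,7,4'-tri-O-benzylapigenin | C=CCc1c(OCc2ccccc2)cc2oc(-c3ccc(OCc4ccccc4)cc3)cc(=O)c2c1OCc1ccccc1 | intermediate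
7 | racemic 6-(2,3-dihydroxypropyl)-5,7,4'-tri-O-benzylapigenin (forms in the flask) | OCC(O)Cc1c(OCc2ccccc2)cc2oc(-c3ccc(OCc4ccccc4)cc3)cc(=O)c2c1OCc1ccccc1 | intermediate
8 | (5,7,4'-tri-O-benzylapigenin-6-yl)acetaldehyde | O=CCc1c(OCc2ccccc2)cc2oc(-c3ccc(OCc4ccccc4)cc3)cc(=O)c2c1OCc1ccccc1 | intermediate
9 | phloroglucinol, benzene-1,3,5-triol | Oc1cc(O)cc(O)c1 | starting material
10 | 1,3,5-tris(methoxymethoxy)benzene | COCOc1cc(OCOC)cc(OCOC)c1 | intermediate
11 | 2,4,6-tris(methoxymethoxy)phenyllithium (forms in the flask) | [Li]c1c(OCOC)cc(OCOC)cc1OCOC | intermediate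
12 | racemic 1-[2,4,6-tris(methoxymethoxy)phenyl]-2-(5,7,4'-tri-O-benzylapigenin-6-yl)ethanol | COCOc1cc(OCOC)c(C(O)Cc2c(OCc3ccccc3)cc3oc(-c4ccc(OCc5ccccc5)cc4)cc(=O)c3c2OCc2ccccc2)c(OCOC)c1 | intermediate
13 | 1-[2,4,6-tris(methoxymethoxy)phenyl]-2-(5,7,4'-tri-O-benzylapigenin-6-yl)ethanone | COCOc1cc(OCOC)c(C(=O)Cc2c(OCc3ccccc3)cc3oc(-c4ccc(OCc5ccccc5)cc4)cc(=O)c3c2OCc2ccccc2)c(OCOC)c1 | intermediate
14 | 1-(2,4,6-trihydroxyphenyl)-2-(5,7,4'-tri-O-benzylapigenin-6-yl)ethanone | O=C(Cc1c(OCc2ccccc2)cc2oc(-c3ccc(OCc4ccccc4)cc3)cc(=O)c2c1OCc1ccccc1)c1c(O)cc(O)cc1O | intermediate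
15 | 1-[2-hydroxy-4,6-bis(benzyloxy)phenyl]-2-(5,7,4'-tri-O-benzylapigenin-6-yl)ethanone | O=C(Cc1c(OCc2ccccc2)cc2oc(-c3ccc(OCc4ccccc4)cc3)cc(=O)c2c1OCc1ccccc1)c1c(O)cc(OCc2ccccc2)cc1OCc1ccccc1 | intermediate
16 | 4-methoxybenzoyl chloride | COc1ccc(C(=O)Cl)cc1 | starting material
17 | 4-methoxybenzoate ester of the phenol of 15 (forms in the flask) | O=C(Cc1c(OCc2ccccc2)cc2oc(-c3ccc(OCc4ccccc4)cc3)cc(=O)c2c1OCc1ccccc1)c1c(OC(=O)c2ccc(OC)cc2)cc(OCc2ccccc2)cc1OCc1ccccc1 | intermediate
18 | racemic 1-[2-hydroxy-4,6-bis(benzyloxy)phenyl]-3-(4-methoxyphenyl)-2-(5,7,4'-tri-O-benzylapigenin-6-yl)propane-1,3-dione (forms in the flask) | COc1ccc(C(=O)C(C(=O)c2c(O)cc(OCc3ccccc3)cc2OCc2ccccc2)c2c(OCc3ccccc3)cc3oc(-c4ccc(OCc5ccccc5)cc4)cc(=O)c3c2OCc2ccccc2)cc1 | intermediate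
19 | racemic 5,7-bis(benzyloxy)-2-hydroxy-2-(4-methoxyphenyl)-3-(5,7,4'-tri-O-benzylapigenin-6-yl)chroman-4-one, diastereomer mixture (forms in the flask) | COc1ccc(C2(O)Oc3cc(OCc4ccccc4)cc(OCc4ccccc4)c3C(=O)C2c2c(OCc3ccccc3)cc3oc(-c4ccc(OCc5ccccc5)cc4)cc(=O)c3c2OCc2ccccc2)cc1 | intermediate
20 | penta-O-benzyl ether of the target, 5,7-bis(benzyloxy)-2-(4-methoxyphenyl)-3-(5,7,4'-tri-O-benzylapigenin-6-yl)-4H-chromen-4-one | COc1ccc(-c2oc3cc(OCc4ccccc4)cc(OCc4ccccc4)c3c(=O)c2-c2c(OCc4ccccc4)cc3oc(-c4ccc(OCc5ccccc5)cc4)cc(=O)c3c2OCc2ccccc2)cc1 | intermediate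
21 | target | COc1ccc(-c2oc3cc(O)cc(O)c3c(=O)c2-c2c(O)cc3oc(-c4ccc(O)cc4)cc(=O)c3c2O)cc1 | target

**Step count**

Total step count: 12
Longest linear sequence: 11 (steps 1–5 and 7–12, from apigenin)

**Steps most likely to fail**

1. Step 11 (key step). The acyl shift must load a carbon that lies between two ortho benzyloxy groups. The sequence may stall after O-aroylation, drift into enol aroylation, or fall back by retro-Claisen cleavage before the ring closes. The fallback runs from 15 back to 20 and makes the same two bonds at the aldehyde oxidation level. Compound 15 is condensed with 4-methoxybenzaldehyde (piperidine, toluene–EtOH, reflux, removal of water). Knoevenagel condensation and oxa-Michael closure should give the 2,3-diarylchroman-4-one F1 as a racemic cis/trans mixture. Dehydrogenation with DDQ in hot dioxane erases both centres and leads to 20.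

2. Step 7. The basic aryllithium may enolise the arylacetaldehyde instead of adding to it, or it may attack the pyranone of the flavone. The fallback runs from 8 back to 13 and replaces the carbanion addition with a catalysed acylation by a non-basic organometal. Pinnick oxidation of 8 (NaClO2, NaH2PO4, 2-methyl-2-butene, t-BuOH–THF–H2O) should give the arylacetic acid F2. Oxalyl chloride with catalytic DMF then gives the acid chloride F3. Aryllithium 11 is transmetalated with ZnCl2 to the arylzinc chloride F4. Negishi-type acylation of F4 with F3 (Pd(PPh3)4 cat., THF, 0 °C to rt) gives ketone 13 directly, so step 8 also falls away.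

3. Step 10. Over-alkylation of the chelated phenol, benzylation at a ring carbon of the phloroglucinol nucleus, or alkylation of the activated CH2 may erode the selectivity. The fallback runs from 14 to 21 and gives ring A no ether protection. Triol 14 is treated with more than three equivalents of 16 under the conditions of step 11. All three phenols are aroylated, and one ortho ester feeds the acyl shift and the ring closure. The other two esters stay as temporary protection in the 5,7-bis(4-methoxybenzoate) F5. Methanolysis (K2CO3 cat., MeOH–THF, rt) should free the 5,7-diol F6, and hydrogenolysis as in step 12 gives 21.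

**Further compounds**

F1 | step 11 | racemic 5,7-bis(benzyloxy)-2-(4-methoxyphenyl)-3-(5,7,4'-tri-O-benzylapigenin-6-yl)chroman-4-one, cis/trans mixture | COc1ccc(C2Oc3cc(OCc4ccccc4)cc(OCc4ccccc4)c3C(=O)C2c2c(OCc3ccccc3)cc3oc(-c4ccc(OCc5ccccc5)cc4)cc(=O)c3c2OCc2ccccc2)cc1
F2 | step 7 | (5,7,4'-tri-O-benzylapigenin-6-yl)acetic acid | O=C(O)Cc1c(OCc2ccccc2)cc2oc(-c3ccc(OCc4ccccc4)cc3)cc(=O)c2c1OCc1ccccc1
F3 | step 7 | (5,7,4'-tri-O-benzylapigenin-6-yl)acetyl chloride | O=C(Cl)Cc1c(OCc2ccccc2)cc2oc(-c3ccc(OCc4ccccc4)cc3)cc(=O)c2c1OCc1ccccc1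
F4 | step 7 | 2,4,6-tris(methoxymethoxy)phenylzinc chloride | Cl[Zn]c1c(OCOC)cc(OCOC)cc1OCOC
F5 | step 10 | 5,7-bis(4-methoxybenzoyloxy)-2-(4-methoxyphenyl)-3-(5,7,4'-tri-O-benzylapigenin-6-yl)-4H-chromen-4-one | COc1ccc(-c2oc3cc(OC(=O)c4ccc(OC)cc4)cc(OC(=O)c4ccc(OC)cc4)c3c(=O)c2-c2c(OCc4ccccc4)cc3oc(-c4ccc(OCc5ccccc5)cc4)cc(=O)c3c2OCc2ccccc2)cc1
F6 | step 10 | 5,7-dihydroxy-2-(4-methoxyphenyl)-3-(5,7,4'-tri-O-benzylapigenin-6-yl)-4H-chromen-4-one | COc1ccc(-c2oc3cc(O)cc(O)c3c(=O)c2-c2c(OCc4ccccc4)cc3oc(-c4ccc(OCc5ccccc5)cc4)cc(=O)c3c2OCc2ccccc2)cc1
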